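**Retrosynthetic overview**
1. Rings and numbering: A azepine (N4, C5–C8, C9, C9a); B pyrrole (N4, C9a, C1, C2, C3); C carbocycle (C9a, C1, C12, C11, C10, C9); D fused lactone (C11–O–C14–C13–C12); E pendant lactone (C18–C21) on C3.
2. Last disconnections: ring E comes from a γ-keto ester on C3. C18 is set by asymmetric transfer hydrogenation and C20 is bought in a zinc homoenolate. The C10 ethyl group comes from a C10 formyl group.
3. Key disconnection: C9a–C9 together with C10–C11. An intramolecular Diels–Alder reaction closes rings A and C at once, turns a 2-silyloxyfuran into ring D, and sets C9–C13 from a precursor whose core has no stereocentre.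
4. Enabling feature: C9a=C1 of ring B and C12/C11 of ring D are joined by the C1–C12 bond. The furan (dienol) form of ring D therefore completes an s-cis diene C9a=C1–C12=C11, which ends at the two atoms that must bond to C9 and C10. N4, next to C9a, carries the (CH2)4 chain that delivers the C9=C10 enal.
5. Precursor assembly: bromopyrrole ester, 6-bromohexene, zinc reagent and bromobutenolide are joined by N-alkylation, Negishi acylation, Suzuki coupling, silylation and cross-metathesis. Ring order: B and D (bought), then A + C (step 8), then E (step 11).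

Key step: step 8

Remark: the (R)-zinc homoenolate solution in THF and 3-methyltetronic acid are taken as commercially available.

**Step 1**
Reactants: 1 methyl 4-bromo-1H-pyrrole-2-carboxylate; 2 6-bromohex-1-ene
Product: 3 methyl 4-bromo-1-(hex-5-en-1-yl)-1H-pyrrole-2-carboxylate
Conditions: K2CO3, DMF, 60 °C
Reagents that add atoms: none
Why: The ester-acidified pyrrole N–H is deprotonated by carbonate and the anion undergoes SN2 N-alkylation with the primary bromide.

**Step 2**
Reactants: 3 methyl 4-bromo-1-(hex-5-en-1-yl)-1H-pyrrole-2-carboxylate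
Product: 4 4-bromo-1-(hex-5-en-1-yl)-1H-pyrrole-2-carboxylic acid
Conditions: LiOH, THF/MeOH/H2O, 50 °C; then 1 M HCl
Reagents that add atoms: lithium hydroxide, [Li+].[OH-]
Why: Ordinary ester saponification, which touches neither the bromide nor the alkene.

**Step 3**
Reactants: 4 4-bromo-1-(hex-5-en-1-yl)-1H-pyrrole-2-carboxylic acid; 5 (R)-(3-methoxy-2-methyl-3-oxopropyl)zinc bromide
Product: 7 methyl (S)-4-[4-bromo-1-(hex-5-en-1-yl)-1H-pyrrol-2-yl]-2-methyl-4-oxobutanoate, via acid chloride 6 (not isolated)
Conditions: (COCl)2, cat. DMF, CH2Cl2, 0 °C to rt, concentrate; then 5, Pd(PPh3)4 (3 mol %), THF, 0 °C to rt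
Reagents that add atoms: oxalyl chloride, O=C(Cl)C(=O)Cl (chlorine of 6)
Why: Negishi acylation, in which zerovalent palladium inserts into the acyl chloride much faster than into the electron-rich pyrrole C–Br bond, the zinc homoenolate transfers its primary carbon so that the neighbouring stereocentre (the later C20) is retained, and the deactivated ketone is not attacked again.

**Step 4**
Reactants: 8 4-hydroxy-3-methylfuran-2(5H)-one (3-methyltetronic acid)
Product: 9 4-bromo-3-methylfuran-2(5H)-one
Conditions: (COBr)2, cat. DMF, CH2Cl2, 0 °C to rt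
Reagents that add atoms: oxalyl bromide, O=C(Br)C(=O)Br
Why: Vilsmeier-type bromodehydroxylation, in which the vinylogous acid OH is activated and replaced by bromide through addition–elimination.

**Step 5**
Reactants: 7 methyl (S)-4-[4-bromo-1-(hex-5-en-1-yl)-1H-pyrrol-2-yl]-2-methyl-4-oxobutanoate; 9 4-bromo-3-methylfuran-2(5H)-one; 10 bis(pinacolato)diboron
Product: 12 methyl (S)-4-[1-(hex-5-en-1-yl)-4-(4-methyl-5-oxo-2,5-dihydrofuran-3-yl)-1H-pyrrol-2-yl]-2-methyl-4-oxobutanoate, via pinacol boronate 11 (not isolated)
Conditions: 10, Pd(dppf)Cl2 (5 mol %), KOAc, 1,4-dioxane, 90 °C; then 9, aq. K3PO4, 70 °C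
Reagents that add atoms: none
Why: One-pot Miyaura borylation and Suzuki–Miyaura coupling, in which zerovalent palladium inserts readily into the electron-poor vinylogous acyl bromide 9 and the C1–C12 bond forms without touching the terminal alkene or C20.

**Step 6**
Reactants: 12 methyl (S)-4-[1-(hex-5-en-1-yl)-4-(4-methyl-5-oxo-2,5-dihydrofuran-3-yl)-1H-pyrrol-2-yl]-2-methyl-4-oxobutanoate
Product: 13 methyl (S)-4-[1-(hex-5-en-1-yl)-4-{4-methyl-5-[(triisopropylsilyl)oxy]furan-3-yl}-1H-pyrrol-2-yl]-2-methyl-4-oxobutanoate
Conditions: TIPSOTf (1.1 equiv), Et3N, CH2Cl2, −78 to 0 °C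
Reagents that add atoms: triisopropylsilyl trifluoromethanesulfonate, CC(C)[Si](C(C)C)(C(C)C)OS(=O)(=O)C(F)(F)F
Why: Soft enolisation (silyl triflate/amine) of the butenolide, whose γ-deprotonation is driven by formation of the aromatic furan and should therefore outrun enol silane formation at the hindered C18 ketone, with no stereocentre touched.

**Step 7**
Reactants: 13 methyl (S)-4-[1-(hex-5-en-1-yl)-4-{4-methyl-5-[(triisopropylsilyl)oxy]furan-3-yl}-1H-pyrrol-2-yl]-2-methyl-4-oxobutanoate; 14 (E)-but-2-enal
Product: 15 methyl (S)-2-methyl-4-[4-{4-methyl-5-[(triisopropylsilyl)oxy]furan-3-yl}-1-[(E)-7-oxohept-5-en-1-yl]-1H-pyrrol-2-yl]-4-oxobutanoate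
Conditions: 14 (5 equiv), second-generation Hoveyda–Grubbs catalyst (5 mol %), CH2Cl2, 30 °C; filtration through Et3N-deactivated silica
Reagents that add atoms: none
Why: Olefin cross-metathesis of a terminal alkene with an electron-poor enal partner should give the (E)-enal under neutral conditions, the aromatic furan and pyrrole C=C bonds being inert to the ruthenium alkylidene.

**Step 8**
Reactants: 15 methyl (S)-2-methyl-4-[4-{4-methyl-5-[(triisopropylsilyl)oxy]furan-3-yl}-1-[(E)-7-oxohept-5-en-1-yl]-1H-pyrrol-2-yl]-4-oxobutanoate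
Product: 18 tetracyclic aldehyde (9R,10R,11S,12S,13S,20S), via primary cycloadduct 16 (not isolated), via silyl ketene acetal 17 (not isolated)
Conditions: (2S,5S)-5-benzyl-2-tert-butyl-3-methylimidazolidin-4-one·2,4-dinitrobenzoic acid (20 mol %), H2O (2 equiv), CH2Cl2 (0.005 M), −20 °C; then aq. citric acid, THF, 0 °C
Reagents that add atoms: none
Why: Proposed new method: the imidazolidinone salt converts the enal into an (E)-iminium ion whose C9=C10 bond adds across the electron-rich s-cis diene C9a=C1–C12=C11 (one C=C of pyrrole ring B and one C=C of the silyloxyfuran) in a concerted but asynchronous (4+2) cycloaddition to 16, an acid-mediated 1,3-proton shift from C9a to C12 restores the pyrrole (17), and C13-protonation of the cyclic silyl ketene acetal with loss of the silyl group to water leaves lactone D (18). The closest known reaction types are the iminium-catalysed intramolecular Diels–Alder reaction of trienals and the iminium-catalysed Diels–Alder reaction of vinylindoles and vinylpyrroles with enals followed by rearomatisation, whereas a diene assembled from two different heteroarenes and a tether that closes a seven-membered ring have not been shown. Ring C closes as the six-membered (4+2) ring and ring A closes in the fused type 1 mode, the five-atom link N4–C5–C6–C7–C8 joining diene terminus C9a to dienophile carbon C9 so that the C9a–C9 bond completes the azepine. C9 and C10 take their absolute configuration from the benzyl and tert-butyl groups of the (2S,5S)-catalyst, which leave only the Re face of C9 open, and their trans relation from the (E)-alkene, while C11 follows from the endo transition state (iminium carbon stacked over the furan and tether exo), which sets the formyl group cis to the C11–O bond. C12 and C13 are set by delivery of both protons to the convex face of the folded C/D bicycle, opposite to C10, which makes H11, H12 and H13 all cis and leaves the C13 methyl group on the concave face as the kinetic product. The step needs attack at C9a and not at C3 (C3 is blocked by the acyl group, which also disfavours a simple Friedel–Crafts stop), ring closure ahead of intermolecular vinylogous Mukaiyama–Michael addition at C11 (high dilution, and the intramolecular C11–C9 mode would need a ten-membered ring) and catalysis ahead of the thermal background (low temperature).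

**Step 9**
Reactants: 18 tetracyclic aldehyde (9R,10R,11S,12S,13S,20S)
Product: 19 10-vinyl tetracycle (9R,10R,11R,12S,13S,20S)
Conditions: Ph3PCH3Br, KHMDS, THF, 0 °C; then 18, −78 to −20 °C
Reagents that add atoms: methyltriphenylphosphonium bromide, C[P+](c1ccccc1)(c1ccccc1)c1ccccc1.[Br-]
Why: Wittig methylenation, in which the non-stabilised ylide attacks the aliphatic aldehyde far faster than the deactivated pyrrolyl ketone, the ester or the lactone, and the low temperature should keep C10 and C13 from enolising.

**Step 10**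
Reactants: 19 10-vinyl tetracycle (9R,10R,11R,12S,13S,20S)
Product: 20 10-ethyl keto ester (9R,10R,11R,12S,13S,20S)
Conditions: H2 (1 atm), Pd/C, EtOAc, rt
Reagents that add atoms: none
Why: Heterogeneous catalytic hydrogenation saturates only the monosubstituted alkene, the acylpyrrole being inert at one atmosphere.

**Step 11**
Reactants: 20 10-ethyl keto ester (9R,10R,11R,12S,13S,20S)
Product: 22 CNP0232452.1 (9R,10R,11R,12S,13S,18R,20S), via hydroxy ester 21 (not isolated)
Conditions: RuCl[(R,R)-TsDPEN](p-cymene) (2 mol %), HCO2H/Et3N, CH2Cl2, 30 °C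
Reagents that add atoms: none
Why: Noyori–Ikariya asymmetric transfer hydrogenation of the aryl-type ketone, in which the (R,R)-catalyst should give the (18R)-carbinol regardless of the remote centres, and the hydroxyl group then closes ring E on the methyl ester (5-exo-trig) with C20 untouched, giving the trans-3,5-disubstituted lactone.

**Compound list**
1 | methyl 4-bromo-1H-pyrrole-2-carboxylate | COC(=O)c1cc(Br)c[nH]1 | starting material
2 | 6-bromohex-1-ene | C=CCCCCBr | starting material
3 | methyl 4-bromo-1-(hex-5-en-1-yl)-1H-pyrrole-2-carboxylate | COC(=O)c1cc(Br)cn1CCCCC=C | intermediate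
4 | 4-bromo-1-(hex-5-en-1-yl)-1H-pyrrole-2-carboxylic acid | OC(=O)c1cc(Br)cn1CCCCC=C | intermediate
5 | (R)-(3-methoxy-2-methyl-3-oxopropyl)zinc bromide | Br[Zn]C[C@H](C)C(=O)OC | starting material
6 | 4-bromo-1-(hex-5-en-1-yl)-1H-pyrrole-2-carbonyl chloride | ClC(=O)c1cc(Br)cn1CCCCC=C | intermediate
7 | methyl (S)-4-[4-bromo-1-(hex-5-en-1-yl)-1H-pyrrol-2-yl]-2-methyl-4-oxobutanoate | C=CCCCCn1cc(Br)cc1C(=O)C[C@H](C)C(=O)OC | intermediate
8 | 4-hydroxy-3-methylfuran-2(5H)-one | CC1=C(O)COC1=O | starting material
9 | 4-bromo-3-methylfuran-2(5H)-one | CC1=C(Br)COC1=O | intermediate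
10 | bis(pinacolato)diboron | CC1(C)OB(OC1(C)C)B1OC(C)(C)C(C)(C)O1 | starting material
11 | pinacol boronate of 7 (Bpin in place of Br) | C=CCCCCn1cc(B2OC(C)(C)C(C)(C)O2)cc1C(=O)C[C@H](C)C(=O)OC | intermediate
12 | pyrrolyl butenolide (S) | C=CCCCCn1cc(C2=C(C)C(=O)OC2)cc1C(=O)C[C@H](C)C(=O)OC | intermediate
13 | pyrrolyl 2-(triisopropylsilyloxy)furan (S) | C=CCCCCn1cc(-c2coc(O[Si](C(C)C)(C(C)C)C(C)C)c2C)cc1C(=O)C[C@H](C)C(=O)OC | intermediate
14 | (E)-but-2-enal | C/C=C/C=O | starting material
15 | (E)-enal with silyloxyfuran–pyrrole diene (S) | O=C/C=C/CCCCn1cc(-c2coc(O[Si](C(C)C)(C(C)C)C(C)C)c2C)cc1C(=O)C[C@H](C)C(=O)OC | intermediate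
16 | primary (4+2) adduct: C1=C12 alkene, sp3 C9a with 9a-H trans to 9-H, C9–C11 as in 18 | O=C[C@H]1[C@H]2OC(O[Si](C(C)C)(C(C)C)C(C)C)=C(C)C2=C2C=C(C(=O)C[C@H](C)C(=O)OC)N3CCCC[C@H]1[C@@H]23 | intermediate
17 | rearomatised cyclic silyl ketene acetal, C9–C12 as in 18 | O=C[C@H]1[C@H]2OC(O[Si](C(C)C)(C(C)C)C(C)C)=C(C)[C@H]2c2cc(C(=O)C[C@H](C)C(=O)OC)n3c2[C@@H]1CCCC3 | intermediate
18 | tetracyclic aldehyde (9R,10R,11S,12S,13S,20S) | O=C[C@H]1[C@H]2OC(=O)[C@@H](C)[C@H]2c2cc(C(=O)C[C@H](C)C(=O)OC)n3c2[C@@H]1CCCC3 | intermediate
19 | 10-vinyl tetracycle (9R,10R,11R,12S,13S,20S) | C=C[C@H]1[C@H]2OC(=O)[C@@H](C)[C@H]2c2cc(C(=O)C[C@H](C)C(=O)OC)n3c2[C@@H]1CCCC3 | intermediate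
20 | 10-ethyl keto ester (9R,10R,11R,12S,13S,20S) | CC[C@H]1[C@H]2OC(=O)[C@@H](C)[C@H]2c2cc(C(=O)C[C@H](C)C(=O)OC)n3c2[C@@H]1CCCC3 | intermediate
21 | (18R)-hydroxy ester | CC[C@H]1[C@H]2OC(=O)[C@@H](C)[C@H]2c2cc([C@H](O)C[C@H](C)C(=O)OC)n3c2[C@@H]1CCCC3 | intermediate
22 | CNP0232452.1 (9R,10R,11R,12S,13S,18R,20S) | CC[C@H]1[C@H]2OC(=O)[C@@H](C)[C@H]2c2cc([C@H]3C[C@H](C)C(=O)O3)n3c2[C@@H]1CCCC3 | target

**Totals**
Total step count: 11. Longest linear sequence: 10 (steps 1–3 and 5–11).

**Steps most likely to fail**

**1. Step 8 (Proposed new method).**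
- What may go wrong: the acyl-tempered diene and the slow closure of the seven-membered tether ring may let other processes win. These are intermolecular vinylogous Mukaiyama–Michael addition at C11, protodesilylation back to the butenolide, β-elimination of the C11 carboxylate through the enamine, and poor endo/exo selectivity.
- Fallback (established reaction types; sets out from 13, returns at 18): cross-metathesis of 13 with (S)-3-acryloyl-4-benzyloxazolidin-2-one should give the N-enoyl oxazolidinone F1.
- The aprotic, chelation-controlled Me2AlCl-promoted auxiliary Diels–Alder reaction of this imide (CH2Cl2, −30 °C, aq. citric acid work-up) should give the tetracyclic imide F2. The benzyl group shields the same alkene face as the catalyst did.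
- LiSEt (THF, 0 °C) exchanges the auxiliary to give the ethyl thioester F3. Fukuyama reduction (Et3SiH, Pd/C, acetone) then returns aldehyde 18.

**2. Step 9.**
- What may go wrong: the basic ylide may enolise the β-acyloxy aldehyde. This would cause epimerisation at C10, E1cB opening of ring D, or drift of the concave C13 methyl group to the convex face.
- Fallback (sets out from 18, returns at 20, skipping 19): non-basic, aldehyde-selective addition of MeTi(OiPr)3 (THF, −40 °C) should give the secondary alcohol F4. Both carbinol epimers are usable.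
- 1,1'-Thiocarbonyldiimidazole (DMAP, CH2Cl2) converts F4 into the imidazolylthiocarbonate F5. Barton–McCombie deoxygenation (Bu3SnH, AIBN, toluene, 80 °C) then gives 20.

**3. Step 11.**
- What may go wrong: hydride transfer to the electron-rich ketone may be sluggish. The pyrrolyl carbinol may also ionise in the formic acid medium, with loss of configuration at C18 or over-reduction.
- Fallback (sets out from 20, returns at 22): Luche reduction (NaBH4, CeCl3·7H2O, MeOH, −40 °C) without stereocontrol gives 21 together with the (18S)-hydroxy ester F6.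
- Both lactonise with Et3N in toluene to 22 and the cis-lactone F7, which are separated by chromatography.
- F7 is re-equilibrated at C18 through its azafulvenium carboxylate ion pair (cat. camphorsulfonic acid, CH2Cl2, 0 °C) and recycled, so that the material funnels to 22.

**Further compounds**
F1 | step 8 | N-enoyl oxazolidinone of the silyloxyfuran–pyrrole diene | O=C(/C=C/CCCCn1cc(-c2coc(O[Si](C(C)C)(C(C)C)C(C)C)c2C)cc1C(=O)C[C@H](C)C(=O)OC)N1[C@@H](Cc2ccccc2)COC1=O
F2 | step 8 | tetracyclic imide (C10 acyl oxazolidinone) | O=C([C@H]1[C@H]2OC(=O)[C@@H](C)[C@H]2c2cc(C(=O)C[C@H](C)C(=O)OC)n3c2[C@@H]1CCCC3)N1[C@@H](Cc2ccccc2)COC1=O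
F3 | step 8 | C10 S-ethyl thioester | CCSC(=O)[C@H]1[C@H]2OC(=O)[C@@H](C)[C@H]2c2cc(C(=O)C[C@H](C)C(=O)OC)n3c2[C@@H]1CCCC3
F4 | step 9 | C10 1-hydroxyethyl tetracycle (carbinol epimers) | CC(O)[C@H]1[C@H]2OC(=O)[C@@H](C)[C@H]2c2cc(C(=O)C[C@H](C)C(=O)OC)n3c2[C@@H]1CCCC3
F5 | step 9 | imidazolylthiocarbonate of F4 | CC(OC(=S)n1ccnc1)[C@H]1[C@H]2OC(=O)[C@@H](C)[C@H]2c2cc(C(=O)C[C@H](C)C(=O)OC)n3c2[C@@H]1CCCC3
F6 | step 11 | (18S)-hydroxy ester | CC[C@H]1[C@H]2OC(=O)[C@@H](C)[C@H]2c2cc([C@@H](O)C[C@H](C)C(=O)OC)n3c2[C@@H]1CCCC3
F7 | step 11 | (18S)-epimer of 22 (cis-lactone E) | CC[C@H]1[C@H]2OC(=O)[C@@H](C)[C@H]2c2cc([C@@H]3C[C@H](C)C(=O)O3)n3c2[C@@H]1CCCC3
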